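Watch the reagent first. Each flask holds a racemate, a single-handed catalyst at a small loading, and a different charge of reagent, and the question is how much left-handed product stands at the end.

in all of them: left-handed substrate 0.10 M; right-handed substrate 0.10 M; free catalyst 0.13 mol%
- blue: reagent 0.30 equiv; run made earlier
- grey: reagent 6.2 equiv; run made earlier
- dusk: reagent 0.400 equiv; time 20 h
- autumn: reagent 1.20 equiv; time 20 h
- noon: reagent 3.00 equiv; time 20 h
- midnight: reagent 10.0 equiv; time 20 h

| run | time / h | left-handed product / % | left-handed substrate / % |
|---|---|---|---|
| blue | 3.00 | 3 | 47 |
| blue | 6.00 | 3 | 45 |
| blue | 8.00 | 4 | 46 |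
| blue | 12.0 | 6 | 39 |
| blue | 15.0 | 9 | 46 |
| grey | 3.00 | 29 | 22 |
| grey | 6.00 | 42 | 9 |
| grey | 8.00 | 44 | 4 |
| grey | 12.0 | 47 | 5 |
| grey | 15.0 | 46 | 2 |

(standard deviation of a reading: 2 percentage points)

- free catalyst is single-handed; left-handed substrate and right-handed substrate are mirror images of each other, charged as a racemate, each of them at the stated concentration
- the earlier runs were read with a standard deviation of 2 percentage points
- on the list of suspects stand: reagent + free catalyst -> spent catalyst A; free catalyst + right-handed substrate <-> catalyst intermediate B; reagent + catalyst intermediate A -> free catalyst + left-handed product; reagent + catalyst intermediate B -> free catalyst + right-handed product; 2 free catalyst -> spent catalyst B; free catalyst + left-handed substrate <-> catalyst intermediate A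
- "hardly changes" means that all values lie within two and a half points (for a concentration: within two and a half percent of the largest)

- amount of left-handed product at the end, in percent of the left-handed substrate and right-handed substrate together charged for dusk, autumn, noon, midnight, in this order
- how the row runs (falls all the way / rises all the way / falls, then rises / rises, then falls / hardly changes)

I solved the two ends first. Left-handed substrate is half of what is charged, which is the ceiling for left-handed product when reagent abounds. Dusk, with 0.400 equivalents, is different: reagent is the limiting reagent there, and it can make 20.0% of product.

To join the ends I needed one number, which I called the clock: 0.0441 h⁻¹, the first-order loss rate of left-handed substrate per equivalent of reagent. I read it from grey at 3.00 h. Converting the left-handed substrate fully takes 16.1% of grey's reagent, so I treated that flask as pseudo-first-order. Blue's last reading, with its scatter of 2 percentage points, gave 0.0441 h⁻¹.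

Running the clock for 20 h gave dusk 14.9%, autumn 32.7%, noon 46.5% and midnight 50.0%, a rising row. Dusk was the weak link: 14.9% is less than the cap, yet that reckoning spends 74.5% of the reagent, so holding the reagent constant was unsound for dusk. I reforged that link by letting the rate follow reagent and left-handed substrate as both fall, and dusk came down to 10.8%.

The forecast read 14%, 32%, 46% and 49%, rises all the way: “The row rises throughout, flattening towards the ceiling.” Its dusk stands higher than my reforged one.

The flask gave 11.7%, 29.4%, 44.5% and 47.6%, rises all the way, and the forecast held within its tolerance.

    reagent + free catalyst → spent catalyst A (k = 0.310 M⁻¹ h⁻¹)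
    free catalyst + right-handed substrate ⇌ catalyst intermediate B (K = 2.00 M⁻¹, k = 14000 M⁻¹ h⁻¹)
    reagent + catalyst intermediate A → free catalyst + left-handed product (k = 710 M⁻¹ h⁻¹)
    reagent + catalyst intermediate B → free catalyst + right-handed product (k = 150 M⁻¹ h⁻¹)
    2 free catalyst → spent catalyst B (k = 1200 M⁻¹ h⁻¹)
    free catalyst + left-handed substrate ⇌ catalyst intermediate A (K = 24.0 M⁻¹, k = 20000 M⁻¹ h⁻¹)

The reforged clock, applied to noon, gives 43.9% against the flask's 44.5%. Midnight came to 1.4 points below the forecast, and at 20.0 h it held spent catalyst A at 76.6% and spent catalyst B at 22.5% of the catalyst charged, with left-handed substrate down to 2.35% of the two substrates charged.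

(The numbers in the tables are simulated from invented constants; the scatter is artificial.)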